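**Retrosynthetic overview**
1. The target, a 4-hydroxydauc-8-ene-6,10-diyl diangelate, is traced back to a 6-ketone: the C6 carbinol comes from a hydroxyl-directed reduction, and the two angelates from esterification of the two secondary alcohols.
2. Key disconnection: the trans-fused hydroazulenone comes from a cis-decalin by a pinacol-type 1,2-shift of the C1–C6 bond to C5. This contracts the cyclohexane C1–C2–C3–C4–C5–C6 to the cyclopentane and, in the same event, widens the neighbouring cyclohexene to the cycloheptene.
3. Enabling feature: the ring-fusion CH (C5) lies between the tertiary carbinol C4 and the oxygenated C6, and C1 is quaternary. An all-cis C4/C5/C6 triol 5-mesylate of a cis-decalin therefore has an equatorial leaving group antiperiplanar to C6–C1 and a C6–OH that drives the shift; the shift delivers the C4 carbinol, the C6 carbonyl and the trans ring fusion at once.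
4. The decalin comes from a proline-mediated Robinson annulation of 2,5-dimethylcyclohexane-1,3-dione with methyl vinyl ketone. The isopropyl-bearing alkene is made by Wittig olefination and cuprate SN2' opening of the epoxy ketone; the ring-A alkene and C10 carbinol by Saegusa oxidation and directed reduction.
5. Order of ring formation: cyclohexanedione ring (purchased), then the second six-membered ring (aldol condensation, step 3), then both rings resized to five and seven in step 14.

Key step: step 14

Remark: bicyclic compounds are discussed with daucane atom numbers (C1 quaternary methyl carbon, C2, C3, C4 isopropyl carbon, C5, C6, C7, C8 methyl-bearing alkene carbon, C9, C10); the ring fusion is C1/C6 in the decalins and C1/C5 in the hydroazulenes.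
Remark: compounds 4 to 10 are carried as mixtures at the ring carbon bearing the secondary methyl group (C8), which becomes sp2 in step 8; the proline step is assumed to tolerate this remote methyl group as it does the parent triketone.
Remark: the angeloyl mixed anhydride 15 is prepared once, in step 10, on a scale that serves both esterifications (steps 11 and 16), and is kept as a filtered toluene solution at −20 °C under argon.

**Step 1**
Reactants: 1 5-methylcyclohexane-1,3-dione
Product: 2 2,5-dimethylcyclohexane-1,3-dione
Conditions: MeI, aq. KOH, MeOH, 60 °C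
Reagents that add atoms: iodomethane, CI
Why: C-methylation of the stabilised 1,3-dione enolate (standard 2-alkylation of cyclohexane-1,3-diones); the product is an enolisable dione, so no configuration is at stake.

**Step 2**
Reactants: 2 2,5-dimethylcyclohexane-1,3-dione; 3 methyl vinyl ketone
Product: 4 2,5-dimethyl-2-(3-oxobutyl)cyclohexane-1,3-dione (cis/trans mixture)
Conditions: Et3N (cat.), MeOH, rt
Reagents that add atoms: none
Why: Michael addition of the 2-substituted 1,3-dione to the enone (first half of a Robinson annulation); the two achiral isomers converge later.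

**Step 3**
Reactants: 4 triketone
Product: 6 (8aS)-3,8a-dimethyl-3,4,8,8a-tetrahydronaphthalene-1,6(2H,7H)-dione, via cis-ketol 5 (not isolated)
Conditions: L-proline (30 mol %), DMSO, rt
Reagents that add atoms: none
Why: Hajos–Parrish–Eder–Sauer–Wiechert reaction: the L-proline enamine of the side-chain ketone adds to one of the two enantiotopic ring carbonyls, which should set the quaternary carbon C1 (S) as in the parent Wieland–Miescher ketone, and the cis-ketol dehydrates to the enone.

**Step 4**
Reactants: 6 enedione
Product: 7 cis-epoxy diketone (oxirane on C5–C6, cis to the C1 methyl)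
Conditions: 30% H2O2, NaOH (cat.), MeOH, 0 °C
Reagents that add atoms: hydrogen peroxide, OO
Why: Weitz–Scheffer nucleophilic epoxidation: hydroperoxide should add to the enone β-carbon C6 from the face of the angular methyl, as known for 10-methyl-octalones and steroidal 4-en-3-ones, so that the C6–O bond is cis to the C1 methyl; the isolated ketone does not react.

**Step 5**
Reactants: 7 cis-epoxy diketone
Product: 8 ethylidene vinyl oxirane (E/Z mixture)
Conditions: EtPPh3Br, KHMDS, THF, 0 °C; then 7, −78 to 0 °C
Reagents that add atoms: ethyltriphenylphosphonium bromide, CC[P+](c1ccccc1)(c1ccccc1)c1ccccc1.[Br-]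
Why: Wittig olefination at the unhindered α-epoxy ketone, which is more electrophilic and far less hindered than the neopentylic C10 ketone; alkene geometry is irrelevant because the ethylidene carbon becomes the isopropyl CH.

**Step 6**
Reactants: 8 ethylidene vinyl oxirane
Product: 9 hydroxy ketone with C4(isopropyl)=C5 alkene and C6–OH cis to the C1 methyl
Conditions: MeLi (2 equiv), CuI (1 equiv), Et2O, 0 °C; then 8, −78 °C; AcOH/THF quench at −78 °C
Reagents that add atoms: methyllithium, [Li]C
Why: anti-SN2' opening of the vinyl oxirane by the Gilman cuprate: methyl adds to the exocyclic alkene carbon (making isopropyl), the double bond moves to C4=C5 and the oxirane oxygen stays on C6 with unchanged configuration; the ketone survives at −78 °C and the cold acidic quench avoids retro-aldol of the β-ketol alkoxide.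

**Step 7**
Reactants: 9 hydroxy ketone
Product: 10 bis(trimethylsilyl) compound (C10 silyl enol ether, C6 silyl ether)
Conditions: LDA (commercial solution, 2.5 equiv), TMSCl (3 equiv), THF, −78 °C
Reagents that add atoms: chlorotrimethylsilane, C[Si](C)(C)Cl
Why: kinetic deprotonation at C9, the only enolisable position of the C10 ketone, with in situ O-silylation (the tertiary alkoxide is silylated as well).

**Step 8**
Reactants: 10 bis(trimethylsilyl) compound
Product: 12 hydroxy dienone (C8=C9–C10=O enone; C6–OH free), via silyl ether enone 11 (not isolated)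
Conditions: Pd(OAc)2 (1.1 equiv), MeCN, rt; then citric acid (cat.), MeOH, 0 °C
Reagents that add atoms: none
Why: Saegusa–Ito oxidation: the palladium enolate undergoes β-hydride elimination to the C8=C9 enone, which also removes the stereocentre at C8, and mild acidic methanolysis frees the tertiary alcohol.

**Step 9**
Reactants: 12 hydroxy dienone
Product: 13 anti-1,3-diol (C10–OH trans, C6–OH cis to the C1 methyl)
Conditions: Me4NBH(OAc)3, MeCN/AcOH (1:1), −30 to −20 °C
Reagents that add atoms: none
Why: Evans–Saksena reduction: the borohydride bound to the angular C6–OH delivers hydride intramolecularly across the cyclohexenone (chair-like six-membered transition state with the OH axial on ring A), which should give the 1,3-anti diol with 1,2-selectivity.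

**Step 10**
Reactants: 14 angelic acid
Product: 15 angelic 2,4,6-trichlorobenzoic mixed anhydride (filtered toluene solution)
Conditions: 2,4,6-trichlorobenzoyl chloride (1.0 equiv), Et3N (1.1 equiv), toluene, rt; filtration under argon
Reagents that add atoms: 2,4,6-trichlorobenzoyl chloride, O=C(Cl)c1c(Cl)cc(Cl)cc1Cl
Why: first stage of the Yamaguchi protocol: the triethylammonium carboxylate of angelic acid is acylated by the hindered acid chloride to give the mixed anhydride, under conditions too mild to isomerise the Z alkene.

**Step 11**
Reactants: 13 anti-1,3-diol; 15 angelic 2,4,6-trichlorobenzoic mixed anhydride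
Product: 16 C10 angelate
Conditions: 15 (3 equiv), Et3N (1 equiv), toluene, 80 °C
Reagents that add atoms: none
Why: Yamaguchi mixed-anhydride esterification of the only secondary alcohol (the tertiary C6–OH is inert): the two ortho chlorines block the aroyl carbonyl, so the alcohol attacks the angeloyl carbonyl, and the absence of DMAP keeps the Z geometry of the angelate.

**Step 12**
Reactants: 16 C10 angelate
Product: 17 all-cis C4,C5,C6-triol
Conditions: OsO4 (5 mol %), Me3NO·2H2O (1.5 equiv), CH2Cl2, rt
Reagents that add atoms: trimethylamine N-oxide, C[N+](C)(C)[O-]; water, O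
Why: hydrogen-bond-directed dihydroxylation (Donohoe conditions): OsO4 should add to C4=C5 on the face of the allylic C6–OH, which is also the convex face of the cis-decalin, setting C4 and C5 with all three oxygens cis, while the ring-A alkene is deactivated by the allylic ester and shielded by the angular methyl.

**Step 13**
Reactants: 17 all-cis triol
Product: 18 C5 mesylate
Conditions: MsCl, Et3N, CH2Cl2, −20 to 0 °C
Reagents that add atoms: methanesulfonyl chloride, CS(=O)(=O)Cl
Why: sulfonylation (via sulfene) of the only secondary hydroxyl; the two tertiary hydroxyls should not react at low temperature.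

**Step 14**
Reactants: 18 C5 mesylate
Product: 19 trans-fused 4-hydroxy-6-oxo hydroazulene angelate
Conditions: Et3Al (4 equiv), CH2Cl2, −78 to 0 °C; aq. potassium sodium tartrate
Reagents that add atoms: none
Why: Et3Al turns both tertiary hydroxyls into aluminium alkoxides and activates the mesylate; in the ring-B chair that keeps isopropyl equatorial the C5–OMs bond is equatorial and antiperiplanar to the C6–C1 ring bond, so C1 shifts from C6 to C5 with backside displacement of mesylate while the C6 alkoxide collapses to the ketone. The closest known reaction type is the alkoxide- or organoaluminium-promoted pinacol-type (Suzuki–Tsuchihashi) rearrangement of vicinal diol monosulfonates, long used to turn decalin-diol monosulfonates into hydroazulenones. No ring is closed by cyclisation: the single suprafacial 1,2-alkyl shift replaces the C1–C6 bond by a C1–C5 bond, which contracts the cyclohexane to the cyclopentane and enlarges the cyclohexene to the cycloheptene at once. C5 is set by inversion (the new C1–C5 bond forms anti to the leaving group, so H5 ends up trans to the C1 methyl, which is the trans ring fusion), C1 migrates with retention, and C4 and C10 pass through unchanged. The step needs migration of C1 rather than C3 (also antiperiplanar, pushed by the C4 alkoxide) or C7: C1 is the fully substituted, better migrating carbon, C7 is gauche to the leaving group in the populated chair (the flipped chair suffers syn-diaxial methyl/mesylate and isopropyl/CH2 contacts), both alkoxides are cis to the mesylate so no epoxide can form, and no hydrogen is antiperiplanar for elimination. The ester oxygen at C10 is a poor neighbouring group, and the aluminium aldolate formed at low temperature should protect the β-hydroxy ketone from retro-aldol cleavage and C5 epimerisation.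

**Step 15**
Reactants: 19 hydroxy ketone
Product: 20 4,6-diol 10-angelate
Conditions: Me4NBH(OAc)3, MeCN/AcOH (1:1), −30 to 0 °C
Reagents that add atoms: none
Why: Evans–Saksena reduction: hydride is delivered from the boron bound to the C4–OH, which is cis to the C6 carbonyl branch on the cyclopentane, through the only chair transition state the trans-fused ring system allows, which should give the 1,3-anti diol with the required C6 configuration; ester and alkene are untouched.

**Step 16**
Reactants: 20 4,6-diol 10-angelate; 15 angelic 2,4,6-trichlorobenzoic mixed anhydride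
Product: 21 CNP0183261.1
Conditions: 15 (3 equiv), Et3N (1 equiv), toluene, 80 °C
Reagents that add atoms: none
Why: Yamaguchi esterification of the secondary C6–OH with retention of the Z geometry; the tertiary C4–OH does not acylate.

**Compound list**
1 | 5-methylcyclohexane-1,3-dione | CC1CC(=O)CC(=O)C1 | starting material
2 | 2,5-dimethylcyclohexane-1,3-dione | CC1CC(=O)C(C)C(=O)C1 | intermediate
3 | methyl vinyl ketone (but-3-en-2-one) | CC(=O)C=C | starting material
4 | 2,5-dimethyl-2-(3-oxobutyl)cyclohexane-1,3-dione (cis/trans mixture) | CC1CC(=O)C(C)(CCC(C)=O)C(=O)C1 | intermediate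
5 | cis-ketol, 4a-hydroxy-3,8a-dimethyloctahydronaphthalene-1,6-dione, OH cis to the angular methyl (formed and dehydrated in the flask) | CC1CC(=O)[C@@]2(C)CCC(=O)C[C@@]2(O)C1 | intermediate
6 | (8aS)-3,8a-dimethyl-3,4,8,8a-tetrahydronaphthalene-1,6(2H,7H)-dione (epimers at C3) | CC1CC(=O)[C@@]2(C)CCC(=O)C=C2C1 | intermediate
7 | 4a,5-epoxy-3,8a-dimethyloctahydronaphthalene-1,6-dione, oxirane cis to the angular methyl | CC1CC(=O)[C@@]2(C)CCC(=O)[C@@H]3O[C@]23C1 | intermediate
8 | 6-ethylidene-4a,5-epoxy-3,8a-dimethyloctahydronaphthalen-1(2H)-one (E/Z mixture) | CC1CC(=O)[C@@]2(C)CCC(=CC)[C@@H]3O[C@]23C1 | intermediate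
9 | 4a-hydroxy-3,8a-dimethyl-6-(propan-2-yl)-3,4,4a,7,8,8a-hexahydronaphthalen-1(2H)-one, OH cis to the angular methyl | CC1CC(=O)[C@@]2(C)CCC(C(C)C)=C[C@@]2(O)C1 | intermediate
10 | 1,4a-bis(trimethylsilyloxy)-3,8a-dimethyl-6-(propan-2-yl)-3,4,4a,7,8,8a-hexahydronaphthalene | CC1C=C(O[Si](C)(C)C)[C@@]2(C)CCC(C(C)C)=C[C@@]2(O[Si](C)(C)C)C1 | intermediate
11 | 3,8a-dimethyl-6-(propan-2-yl)-4a-(trimethylsilyloxy)-4a,7,8,8a-tetrahydronaphthalen-1(4H)-one (cleaved in the flask) | CC1=CC(=O)[C@@]2(C)CCC(C(C)C)=C[C@@]2(O[Si](C)(C)C)C1 | intermediate
12 | 4a-hydroxy-3,8a-dimethyl-6-(propan-2-yl)-4a,7,8,8a-tetrahydronaphthalen-1(4H)-one | CC1=CC(=O)[C@@]2(C)CCC(C(C)C)=C[C@@]2(O)C1 | intermediate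
13 | 3,8a-dimethyl-6-(propan-2-yl)-1,4,4a,7,8,8a-hexahydronaphthalene-1,4a-diol, 1-OH trans and 4a-OH cis to the angular methyl | CC1=C[C@@H](O)[C@@]2(C)CCC(C(C)C)=C[C@@]2(O)C1 | intermediate
14 | angelic acid, (Z)-2-methylbut-2-enoic acid | C/C=C(/C)C(=O)O | starting material
15 | (Z)-2-methylbut-2-enoic 2,4,6-trichlorobenzoic anhydride (filtered toluene solution, used in steps 11 and 16) | C/C=C(/C)C(=O)OC(=O)c1c(Cl)cc(Cl)cc1Cl | intermediate
16 | 1-O-angelate of diol 13 (4a-OH free) | CC1=C[C@@H](OC(=O)/C(C)=C\C)[C@@]2(C)CCC(C(C)C)=C[C@@]2(O)C1 | intermediate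
17 | 1-angeloyloxy-3,8a-dimethyl-6-(propan-2-yl)-1,4,4a,5,6,7,8,8a-octahydronaphthalene-4a,5,6-triol, all three OH cis to the angular methyl | CC1=C[C@@H](OC(=O)/C(C)=C\C)[C@@]2(C)CC[C@@](O)(C(C)C)[C@H](O)[C@@]2(O)C1 | intermediate
18 | 5-O-methanesulfonate of triol 17 | CC1=C[C@@H](OC(=O)/C(C)=C\C)[C@@]2(C)CC[C@@](O)(C(C)C)[C@H](OS(C)(=O)=O)[C@@]2(O)C1 | intermediate
19 | (3R,3aR,8R,8aS)-3-hydroxy-6,8a-dimethyl-4-oxo-3-(propan-2-yl)-1,2,3,3a,4,5,8,8a-octahydroazulen-8-yl (Z)-2-methylbut-2-enoate | O=C1CC(C)=C[C@@H](OC(=O)/C(C)=C\C)[C@@]2(C)CC[C@@](O)(C(C)C)[C@H]12 | intermediate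
20 | (3R,3aS,4S,8R,8aS)-3,4-dihydroxy-6,8a-dimethyl-3-(propan-2-yl)-1,2,3,3a,4,5,8,8a-octahydroazulen-8-yl (Z)-2-methylbut-2-enoate | O[C@H]1CC(C)=C[C@@H](OC(=O)/C(C)=C\C)[C@@]2(C)CC[C@@](O)(C(C)C)[C@H]12 | intermediate
21 | CNP0183261.1, (3R,3aS,4S,8R,8aS)-3-hydroxy-6,8a-dimethyl-3-(propan-2-yl)-1,2,3,3a,4,5,8,8a-octahydroazulene-4,8-diyl bis[(Z)-2-methylbut-2-enoate] | C/C=C(/C)C(=O)O[C@H]1CC(C)=C[C@@H](OC(=O)/C(C)=C\C)[C@@]2(C)CC[C@@](O)(C(C)C)[C@H]12 | target

Total step count: 16
Longest linear sequence: 15 steps (steps 1 to 9 and 11 to 16, from 1 to 21); step 10 is a one-step branch from 14.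

**Steps most likely to fail**

Step 14 (key step). What may go wrong: shift of the wrong ring bond (C3, pushed by the C4 alkoxide, or C7 from the minor chair), participation of the C10 oxygen at C5, or retro-aldol opening of the product aldolate. The fallback removes the competing donor before the shift. It sets out from 18: TESOTf and 2,6-lutidine at −78 °C should silylate the less hindered tertiary hydroxyl at C4 to give the 4-O-triethylsilyl mesylate F1. KHMDS (1.0 equiv, THF, −78 to 0 °C) then forms only the C6 potassium alkoxide, and the classical alkoxide-driven shift should give the silyl-protected hydroazulenone F2, which has no free β-hydroxyl and cannot undergo retro-aldol cleavage. HF·pyridine in THF removes the silyl group and the route is rejoined at 19.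

Step 4. What may go wrong: poor facial selectivity, with hydroperoxide attacking anti to the angular methyl; that series would end in the cis-fused hydroazulene. The fallback replaces nucleophilic by hydroxyl-directed epoxidation. It sets out from 6: Luche reduction (NaBH4, CeCl3·7H2O, MeOH, −20 °C) should give the enediol F3, whose allylic hydroxyl is pseudo-equatorial and cis to the angular methyl. Epoxidation with mCPBA (Henbest) or VO(acac)2/tBuOOH is then directed by this hydroxyl to the methyl face and should give the epoxy diol F4. Dess–Martin periodinane oxidises both secondary alcohols and the route is rejoined at 7.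

Step 11. What may go wrong: slow acylation of the neopentylic allylic alcohol and Z-to-E isomerisation of the angelate to the tiglate. The fallback builds the Z-enoate on the substrate instead of transferring it. It sets out from 13: esterification with 2-[bis(2,2,2-trifluoroethoxy)phosphoryl]propanoic acid (DCC, DMAP, CH2Cl2) gives the phosphonate ester F5, where no alkene geometry is at stake. Still–Gennari olefination (KHMDS 2 equiv, 18-crown-6, THF, −78 °C, acetaldehyde) should then give the Z-trisubstituted enoate, and the route is rejoined at 16.

**Further compounds**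
F1 | step 14 | 4-O-triethylsilyl ether of mesylate 18 | CC1=C[C@@H](OC(=O)/C(C)=C\C)[C@@]2(C)CC[C@@](O[Si](CC)(CC)CC)(C(C)C)[C@H](OS(C)(=O)=O)[C@@]2(O)C1
F2 | step 14 | 3-O-triethylsilyl ether of hydroxy ketone 19 | O=C1CC(C)=C[C@@H](OC(=O)/C(C)=C\C)[C@@]2(C)CC[C@@](O[Si](CC)(CC)CC)(C(C)C)[C@H]12
F3 | step 4 | 3,8a-dimethyl-1,2,3,4,6,7,8,8a-octahydronaphthalene-1,6-diol, both OH cis to the angular methyl | CC1C[C@H](O)[C@@]2(C)CC[C@H](O)C=C2C1
F4 | step 4 | 4a,5-epoxy-3,8a-dimethyldecahydronaphthalene-1,6-diol, oxirane and both OH cis to the angular methyl | CC1C[C@H](O)[C@@]2(C)CC[C@H](O)[C@@H]3O[C@]23C1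
F5 | step 11 | 1-O-{2-[bis(2,2,2-trifluoroethoxy)phosphoryl]propanoyl} ester of diol 13 | CC1=C[C@@H](OC(=O)C(C)P(=O)(OCC(F)(F)F)OCC(F)(F)F)[C@@]2(C)CCC(C(C)C)=C[C@@]2(O)C1
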